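**Retrosynthetic overview**
1. The target is the erythro (7R,8S) 8-O-4′ neolignan. It is traced back to its C7 silyl ether, and the allyl group to a C1′–H bond: C1′ is the only aromatic C–H with no ortho substituent, so [Ir(OMe)(cod)]2-catalysed borylation and an allyl cross-coupling install it last.
2. Feature used: the ether carbon C4′ of ring B lies between the methoxy-bearing carbons C3′ and C5′ and is joined through oxygen to the secondary stereocentre C8. C4′ is therefore treated as C2 of cyclohexane-1,3-dione, whose carbonyl carbons become C3′ and C5′.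
3. Key disconnection O–C4′: Rh2(OAc)4-catalysed O–H insertion of 2-diazocyclohexane-1,3-dione into the C8 hydroxyl, with C8 untouched. Enol O-methylation, Saegusa–Ito dehydrogenation to the phenol and a second O-methylation follow.
4. The alcohol: C8 comes from ethyl (S)-lactate and C7 from a non-chelate (Felkin–Anh) ArTi(Oi-Pr)3 addition to O-triethylsilyl lactaldehyde. C7–O is then silylated and the C8 triethylsilyl ether removed.
5. Ring order: ring A is bought as 4-bromo-1,2-dimethoxybenzene. The carbocycle of ring B is bought saturated, attached in the key step and aromatized two steps later. No ring is closed anywhere.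

Key step: step 7

Remark on locants: C7 is the carbinol carbon and C8 the ether-bearing carbon of the propane chain; ring A is the 3,4-dimethoxyphenyl ring; ring B is the trioxygenated ring (C4′ carries the ether oxygen, C1′ the allyl group). "R*O" stands for the {(1R,2S)-1-(tert-butyldimethylsilyloxy)-1-(3,4-dimethoxyphenyl)propan-2-yl}oxy group, and the target is the (1R,2S) = (7R,8S) isomer.

Remark on steps 3 and 9: the reagents listed under "Reagents that add atoms" in these two steps supply atoms to the non-isolated intermediates only (Li to 5, Ti(Oi-Pr)3 to 6, Li to 14, SiMe3 to 15). None of these atoms remains in the isolated products 7 and 17.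

**Step 1**
Reactants: 1 ethyl (S)-lactate
Product: 2 ethyl (S)-2-(triethylsilyloxy)propanoate
Conditions: Et3SiCl, imidazole, DMF, 0 °C → rt
Reagents that add atoms: chlorotriethylsilane, CC[Si](Cl)(CC)CC
Why: Imidazole-promoted O-silylation of the secondary alcohol leaves the stereocentre untouched and gives a non-chelating ether that can later be removed beside a tert-butyldimethylsilyl ether.

**Step 2**
Reactants: 2 ethyl (S)-2-(triethylsilyloxy)propanoate
Product: 3 (S)-2-(triethylsilyloxy)propanal
Conditions: i-Bu2AlH (1.05 equiv), CH2Cl2, −78 °C; MeOH, then aq. potassium sodium tartrate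
Reagents that add atoms: none
Why: Partial ester reduction with i-Bu2AlH stops at the aluminium hemiacetal at −78 °C, which releases the aldehyde only on work-up; the crude aldehyde is used at once so that the α-stereocentre does not epimerize.

**Step 3**
Reactants: 3 (S)-2-(triethylsilyloxy)propanal; 4 4-bromo-1,2-dimethoxybenzene
Product: 7 (1R,2S)-1-(3,4-dimethoxyphenyl)-2-(triethylsilyloxy)propan-1-ol, via 3,4-dimethoxyphenyllithium 5 (not isolated), via (3,4-dimethoxyphenyl)titanium triisopropoxide 6 (not isolated)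
Conditions: 4, n-BuLi, THF, −78 °C; ClTi(Oi-Pr)3, −78 → −40 °C; then 3, −78 → 0 °C; aq. NH4Cl
Reagents that add atoms: n-butyllithium, [Li]CCCC; chlorotitanium triisopropoxide, CC(C)O[Ti](Cl)(OC(C)C)OC(C)C
Why: Bromine–lithium exchange and transmetalation give the weakly Lewis-acidic reagent ArTi(Oi-Pr)3, which cannot chelate the α-silyloxy group, so the 1,2-addition follows the polar Felkin–Anh model (C–OSi bond anti to the incoming aryl group) and sets C7 as R, anti to the C8 centre inherited from lactate.

**Step 4**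
Reactants: 7 (1R,2S)-1-(3,4-dimethoxyphenyl)-2-(triethylsilyloxy)propan-1-ol
Product: 8 (1R,2S)-1-(tert-butyldimethylsilyloxy)-1-(3,4-dimethoxyphenyl)-2-(triethylsilyloxy)propane
Conditions: t-BuMe2SiOTf, 2,6-lutidine, CH2Cl2, −78 → 0 °C
Reagents that add atoms: tert-butyldimethylsilyl trifluoromethanesulfonate, CC(C)(C)[Si](C)(C)OS(=O)(=O)C(F)(F)F
Why: Silyl triflate/lutidine silylation is strong enough for the hindered benzylic hydroxyl and takes place at oxygen only, so neither stereocentre is touched.

**Step 5**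
Reactants: 8 (1R,2S)-1-(tert-butyldimethylsilyloxy)-1-(3,4-dimethoxyphenyl)-2-(triethylsilyloxy)propane
Product: 9 (1R,2S)-1-(tert-butyldimethylsilyloxy)-1-(3,4-dimethoxyphenyl)propan-2-ol
Conditions: pyridinium p-toluenesulfonate (0.2 equiv), MeOH/CH2Cl2 (1:1), 0 °C
Reagents that add atoms: none
Why: Acid-catalysed methanolysis distinguishes the two silyl ethers by size, the triethylsilyl ether being cleaved far faster than the tert-butyldimethylsilyl ether, and under mildly acidic conditions the base-promoted 1,2-silyl migration is not expected.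

**Step 6**
Reactants: 10 cyclohexane-1,3-dione
Product: 11 2-diazocyclohexane-1,3-dione
Conditions: 4-acetamidobenzenesulfonyl azide, Et3N, MeCN, 0 °C → rt
Reagents that add atoms: 4-acetamidobenzenesulfonyl azide, CC(=O)Nc1ccc(cc1)S(=O)(=O)N=[N+]=[N-]
Why: Regitz diazo transfer to the doubly activated methylene of a 1,3-dione proceeds under mild amine base and gives the stable acceptor–acceptor diazo compound.

**Step 7**
Reactants: 9 (1R,2S)-1-(tert-butyldimethylsilyloxy)-1-(3,4-dimethoxyphenyl)propan-2-ol; 11 2-diazocyclohexane-1,3-dione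
Product: 12 2-(R*O)-3-hydroxycyclohex-2-en-1-one
Conditions: Rh2(OAc)4 (2 mol%), PhCF3, 80 °C; 11 (1.3 equiv) added over 4 h by syringe pump
Reagents that add atoms: none
Why: Rh2(OAc)4 decomposes 11 with loss of N2 to an electrophilic acceptor–acceptor rhodium carbenoid; the C8 hydroxyl of 9 adds to the carbenoid carbon, and a 1,2-proton shift of the resulting oxonium ylide releases the catalyst and the 2-alkoxy-1,3-dione, which rests as enol 12. The closest known reaction type is the Rh2(OAc)4-catalysed O–H insertion of alcohols, hindered secondary ones included, with cyclic 2-diazo-1,3-diketones. No ring is closed: the six-membered carbocycle of ring B is carried in by 11 and only the O–C4′ bond is formed. No stereocentre is created; C8 keeps its S configuration because the new bond is made at oxygen and none of the bonds to C8 is broken, and C7 is not involved. The step needs chemoselectivity for O–H insertion over Wolff ring contraction, attack on electron-rich ring A, insertion into the acidic enol O–H of 12 and reaction with adventitious water. Slow addition of 11 to a dry solution that always holds the alcohol in excess over the carbenoid, a catalyst that works below the temperature of thermal Wolff rearrangement, and the higher nucleophilicity of a free hydroxyl compared with an arene should secure it.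

**Step 8**
Reactants: 12 2-(R*O)-3-hydroxycyclohex-2-en-1-one
Product: 13 2-(R*O)-3-methoxycyclohex-2-en-1-one
Conditions: Me3SiCHN2, MeOH/PhMe (1:4), 0 °C → rt
Reagents that add atoms: trimethylsilyldiazomethane, C[Si](C)(C)C=[N+]=[N-]
Why: In this diazoalkane O-methylation the vinylogous acid protonates the reagent and its enolate is methylated at oxygen after methanolysis of the silicon, so no base is needed and C-alkylation at C2 is avoided; the two enol oxygens are equivalent by tautomerism, so a single vinylogous ester should form.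

**Step 9**
Reactants: 13 2-(R*O)-3-methoxycyclohex-2-en-1-one
Product: 17 2-(R*O)-3-methoxyphenol, via lithium dienolate 14 (not isolated), via trimethylsilyl dienol ether 15 (not isolated), via cyclohexa-2,5-dienone 16 (not isolated)
Conditions: LiN(i-Pr)2, THF, −78 °C; Me3SiCl, −78 → 0 °C; solvent exchange; Pd(OAc)2 (1.05 equiv), MeCN, rt
Reagents that add atoms: lithium diisopropylamide, CC(C)N([Li])C(C)C; chlorotrimethylsilane, C[Si](C)(C)Cl
Why: Kinetic deprotonation at C6, O-silylation and Saegusa–Ito oxidation (C6 palladation, β-hydride loss from C5) give the cross-conjugated dienone, which tautomerizes to the phenol; the non-acidic conditions spare the benzylic silyl ether, and a dienolate formed at C4 instead would converge on the same phenol.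

**Step 10**
Reactants: 17 2-(R*O)-3-methoxyphenol
Product: 18 tert-butyl{[(1R,2S)-2-(2,6-dimethoxyphenoxy)-1-(3,4-dimethoxyphenyl)propyl]oxy}dimethylsilane
Conditions: MeI, K2CO3, DMF, rt
Reagents that add atoms: iodomethane, CI
Why: Williamson O-methylation of the phenoxide is the only reaction open to the substrate, as no other acidic or nucleophilic site is present.

**Step 11**
Reactants: 18 tert-butyl{[(1R,2S)-2-(2,6-dimethoxyphenoxy)-1-(3,4-dimethoxyphenyl)propyl]oxy}dimethylsilane
Product: 19 tert-butyl{[(1R,2S)-2-[2,6-dimethoxy-4-(4,4,5,5-tetramethyl-1,3,2-dioxaborolan-2-yl)phenoxy]-1-(3,4-dimethoxyphenyl)propyl]oxy}dimethylsilane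
Conditions: [Ir(OMe)(cod)]2 (1.5 mol%), 4,4′-di-tert-butyl-2,2′-bipyridine (3 mol%), B2pin2 (1.0 equiv), THF, 80 °C, sealed tube
Reagents that add atoms: bis(pinacolato)diboron, CC1(C)OB(OC1(C)C)B1OC(C)(C)C(C)(C)O1
Why: Aromatic C–H borylation with the [Ir(OMe)(cod)]2/bipyridine catalyst is governed by sterics, and C1′ of ring B is the only aromatic C–H with no ortho substituent, whereas C2′/C6′ and every C–H of ring A have at least one.

**Step 12**
Reactants: 19 the C1′ pinacol boronate; 20 allyl bromide
Product: 21 tert-butyl{[(1R,2S)-2-(4-allyl-2,6-dimethoxyphenoxy)-1-(3,4-dimethoxyphenyl)propyl]oxy}dimethylsilane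
Conditions: Pd(PPh3)4 (5 mol%), K2CO3, THF/H2O, 60 °C
Reagents that add atoms: none
Why: In this Suzuki–Miyaura coupling, oxidative addition of allyl bromide to zerovalent palladium gives the π-allyl complex [(η3-C3H5)Pd(PPh3)2]Br, and base-assisted transmetalation of the aryl boronate followed by reductive elimination forms the C1′–allyl bond; the moderate temperature should keep the double bond out of conjugation.

**Step 13**
Reactants: 21 tert-butyl{[(1R,2S)-2-(4-allyl-2,6-dimethoxyphenoxy)-1-(3,4-dimethoxyphenyl)propyl]oxy}dimethylsilane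
Product: 22 (1R,2S)-2-(4-allyl-2,6-dimethoxyphenoxy)-1-(3,4-dimethoxyphenyl)propan-1-ol
Conditions: Bu4NF, THF, 0 °C → rt
Reagents that add atoms: none
Why: Fluoride-induced Si–O cleavage frees the C7 hydroxyl without touching either stereocentre, the aryl ether or the allyl group.

**Compound list**
1 | ethyl (S)-lactate | C[C@H](O)C(=O)OCC | starting material
2 | ethyl (S)-2-(triethylsilyloxy)propanoate | C[C@H](O[Si](CC)(CC)CC)C(=O)OCC | intermediate
3 | (S)-2-(triethylsilyloxy)propanal | C[C@H](O[Si](CC)(CC)CC)C=O | intermediate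
4 | 4-bromo-1,2-dimethoxybenzene | COc1ccc(Br)cc1OC | starting material
5 | 3,4-dimethoxyphenyllithium | COc1ccc([Li])cc1OC | intermediate
6 | (3,4-dimethoxyphenyl)titanium triisopropoxide | COc1ccc(cc1OC)[Ti](OC(C)C)(OC(C)C)OC(C)C | intermediate
7 | (1R,2S)-1-(3,4-dimethoxyphenyl)-2-(triethylsilyloxy)propan-1-ol | C[C@H](O[Si](CC)(CC)CC)[C@H](O)c1ccc(OC)c(OC)c1 | intermediate
8 | (1R,2S)-1-(tert-butyldimethylsilyloxy)-1-(3,4-dimethoxyphenyl)-2-(triethylsilyloxy)propane | C[C@H](O[Si](CC)(CC)CC)[C@H](O[Si](C)(C)C(C)(C)C)c1ccc(OC)c(OC)c1 | intermediate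
9 | (1R,2S)-1-(tert-butyldimethylsilyloxy)-1-(3,4-dimethoxyphenyl)propan-2-ol | O[C@@H](C)[C@H](O[Si](C)(C)C(C)(C)C)c1ccc(OC)c(OC)c1 | intermediate
10 | cyclohexane-1,3-dione | O=C1CCCC(=O)C1 | starting material
11 | 2-diazocyclohexane-1,3-dione | [N-]=[N+]=C1C(=O)CCCC1=O | intermediate
12 | 2-{[(1R,2S)-1-(tert-butyldimethylsilyloxy)-1-(3,4-dimethoxyphenyl)propan-2-yl]oxy}-3-hydroxycyclohex-2-en-1-one | O=C1CCCC(O)=C1O[C@@H](C)[C@H](O[Si](C)(C)C(C)(C)C)c1ccc(OC)c(OC)c1 | intermediate
13 | 2-{[(1R,2S)-1-(tert-butyldimethylsilyloxy)-1-(3,4-dimethoxyphenyl)propan-2-yl]oxy}-3-methoxycyclohex-2-en-1-one | O=C1CCCC(OC)=C1O[C@@H](C)[C@H](O[Si](C)(C)C(C)(C)C)c1ccc(OC)c(OC)c1 | intermediate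
14 | lithium 6-{[(1R,2S)-1-(tert-butyldimethylsilyloxy)-1-(3,4-dimethoxyphenyl)propan-2-yl]oxy}-5-methoxycyclohexa-1,5-dien-1-olate | [Li]OC1=CCCC(OC)=C1O[C@@H](C)[C@H](O[Si](C)(C)C(C)(C)C)c1ccc(OC)c(OC)c1 | intermediate
15 | 1-methoxy-2-{[(1R,2S)-1-(tert-butyldimethylsilyloxy)-1-(3,4-dimethoxyphenyl)propan-2-yl]oxy}-3-(trimethylsilyloxy)cyclohexa-1,3-diene | C[Si](C)(C)OC1=CCCC(OC)=C1O[C@@H](C)[C@H](O[Si](C)(C)C(C)(C)C)c1ccc(OC)c(OC)c1 | intermediate
16 | 2-{[(1R,2S)-1-(tert-butyldimethylsilyloxy)-1-(3,4-dimethoxyphenyl)propan-2-yl]oxy}-3-methoxycyclohexa-2,5-dien-1-one | O=C1C=CCC(OC)=C1O[C@@H](C)[C@H](O[Si](C)(C)C(C)(C)C)c1ccc(OC)c(OC)c1 | intermediate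
17 | 2-{[(1R,2S)-1-(tert-butyldimethylsilyloxy)-1-(3,4-dimethoxyphenyl)propan-2-yl]oxy}-3-methoxyphenol | Oc1cccc(OC)c1O[C@@H](C)[C@H](O[Si](C)(C)C(C)(C)C)c1ccc(OC)c(OC)c1 | intermediate
18 | tert-butyl{[(1R,2S)-2-(2,6-dimethoxyphenoxy)-1-(3,4-dimethoxyphenyl)propyl]oxy}dimethylsilane | COc1cccc(OC)c1O[C@@H](C)[C@H](O[Si](C)(C)C(C)(C)C)c1ccc(OC)c(OC)c1 | intermediate
19 | tert-butyl{[(1R,2S)-2-[2,6-dimethoxy-4-(4,4,5,5-tetramethyl-1,3,2-dioxaborolan-2-yl)phenoxy]-1-(3,4-dimethoxyphenyl)propyl]oxy}dimethylsilane | COc1cc(B2OC(C)(C)C(C)(C)O2)cc(OC)c1O[C@@H](C)[C@H](O[Si](C)(C)C(C)(C)C)c1ccc(OC)c(OC)c1 | intermediate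
20 | allyl bromide | C=CCBr | starting material
21 | tert-butyl{[(1R,2S)-2-(4-allyl-2,6-dimethoxyphenoxy)-1-(3,4-dimethoxyphenyl)propyl]oxy}dimethylsilane | C=CCc1cc(OC)c(O[C@@H](C)[C@H](O[Si](C)(C)C(C)(C)C)c2ccc(OC)c(OC)c2)c(OC)c1 | intermediate
22 | (1R,2S)-2-(4-allyl-2,6-dimethoxyphenoxy)-1-(3,4-dimethoxyphenyl)propan-1-ol | C=CCc1cc(OC)c(O[C@@H](C)[C@H](O)c2ccc(OC)c(OC)c2)c(OC)c1 | target

**Step count**
Total: 13 steps. Longest linear sequence: 12 steps (steps 1–5 and 7–13, from 1); step 6 is a one-step branch.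

**Steps most likely to fail, with fallbacks**

(a) Step 7. The carbenoid may be diverted before it meets the hindered hydroxyl, by Wolff ring contraction, by attack on ring A, or by a second insertion into the acidic enol O–H of the product as it accumulates. The fallback gives up the carbenoid construction and makes the C8–O bond at the lactate stage by Mitsunobu inversion. Commercial methyl (R)-lactate and 4-allyl-2,6-dimethoxyphenol (PPh3, DIAD, THF, 0 °C → rt) should give methyl (S)-2-(4-allyl-2,6-dimethoxyphenoxy)propanoate F1. Reduction with i-Bu2AlH (CH2Cl2, −78 °C) should give (S)-2-(4-allyl-2,6-dimethoxyphenoxy)propanal F2, used at once. Addition of the titanium reagent 6 under the non-chelate control of step 3 should then set C7. The fallback sets out from 4 (converted into 6 as in step 3) and comes back to the route at 22.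

(b) Step 9. Silylation of the dienolate may be incomplete, or the dienol ether may hydrolyse back to 13 before palladation, and the stoichiometric oxidation may stall as palladium metal separates. The fallback replaces the Pd(OAc)2 oxidation by a selenoxide syn-elimination. It sets out from 13: LiN(i-Pr)2 (THF, −78 °C) gives 14, and PhSeCl at −78 °C should give 2-(R*O)-3-methoxy-6-(phenylselanyl)cyclohex-2-en-1-one F3, expected as a mixture of C6 epimers. Oxidation with m-CPBA (1.0 equiv, CH2Cl2, −78 °C) should give 2-(R*O)-3-methoxy-6-(phenylseleninyl)cyclohex-2-en-1-one F4, which on warming with i-Pr2NH eliminates to 16 and tautomerizes. It comes back to the route at 17.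

(c) Step 12. The allyl double bond may migrate into conjugation with ring B through Pd–H species, and the electron-rich boronate may protodeboronate in aqueous base. The fallback reverses the polarity of the coupling and works under neutral, anhydrous conditions. It sets out from 19: NaBO3·4H2O (THF/H2O, rt) should give 4-(R*O)-3,5-dimethoxyphenol F5. PhNTf2 and Et3N (CH2Cl2, rt) should give 4-(R*O)-3,5-dimethoxyphenyl trifluoromethanesulfonate F6. Stille coupling with allyltributylstannane (Pd(PPh3)4, LiCl, 1,4-dioxane, 95 °C) should then give the allylarene. It comes back to the route at 21.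

**Further compounds**
F1 | step 7 | methyl (S)-2-(4-allyl-2,6-dimethoxyphenoxy)propanoate | C[C@H](Oc1c(OC)cc(CC=C)cc1OC)C(=O)OC
F2 | step 7 | (S)-2-(4-allyl-2,6-dimethoxyphenoxy)propanal | C[C@H](Oc1c(OC)cc(CC=C)cc1OC)C=O
F3 | step 9 | 2-{[(1R,2S)-1-(tert-butyldimethylsilyloxy)-1-(3,4-dimethoxyphenyl)propan-2-yl]oxy}-3-methoxy-6-(phenylselanyl)cyclohex-2-en-1-one | O=C1C([Se]c2ccccc2)CCC(OC)=C1O[C@@H](C)[C@H](O[Si](C)(C)C(C)(C)C)c1ccc(OC)c(OC)c1
F4 | step 9 | 2-{[(1R,2S)-1-(tert-butyldimethylsilyloxy)-1-(3,4-dimethoxyphenyl)propan-2-yl]oxy}-3-methoxy-6-(phenylseleninyl)cyclohex-2-en-1-one | O=C1C([Se](=O)c2ccccc2)CCC(OC)=C1O[C@@H](C)[C@H](O[Si](C)(C)C(C)(C)C)c1ccc(OC)c(OC)c1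
F5 | step 12 | 4-{[(1R,2S)-1-(tert-butyldimethylsilyloxy)-1-(3,4-dimethoxyphenyl)propan-2-yl]oxy}-3,5-dimethoxyphenol | COc1cc(O)cc(OC)c1O[C@@H](C)[C@H](O[Si](C)(C)C(C)(C)C)c1ccc(OC)c(OC)c1
F6 | step 12 | 4-{[(1R,2S)-1-(tert-butyldimethylsilyloxy)-1-(3,4-dimethoxyphenyl)propan-2-yl]oxy}-3,5-dimethoxyphenyl trifluoromethanesulfonate | COc1cc(OS(=O)(=O)C(F)(F)F)cc(OC)c1O[C@@H](C)[C@H](O[Si](C)(C)C(C)(C)C)c1ccc(OC)c(OC)c1
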